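## Retrosynthetic overview
1. The oxirane is made last, by face- and site-selective dioxirane epoxidation of the ring alkene next to the pentenyl-bearing CH of the corresponding cyclohexadiene.
2. The cyclohexadiene comes from an achiral (2E,4Z,6E,8E)-tetraenyl γ-pyrone by a chiral-Brønsted-acid-catalysed disrotatory 6π electrocyclisation. This new step forms the ring C–C bond and both carbon stereocentres.
3. The tetraene comes from a Negishi union of a (Z)-iodotriene with an (E)-β-iodovinyl γ-pyrone, at the sp2–sp2 bond next to the Z alkene.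
4. The iodotriene comes from (E)-2-methylpent-2-enal by two olefinations. The pyrone comes from pentan-3-one, dimethyl carbonate and (E)-3-iodo-2-methylacrylic acid (from diethyl methylmalonate and iodoform).
5. Ring order: γ-pyrone, then cyclohexadiene, then oxirane.

Assumption: the sense of induction of the new catalyst cannot be predicted, so the route is written for the form that gives 25; a first run shows which form that is.

## Route

Step 1
Reactants: 1 (E)-2-methylpent-2-enal; 2 2-(triphenylphosphoranylidene)propanal
Product: 3 (2E,4E)-2,4-dimethylhepta-2,4-dienal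
Conditions: PhMe, 100 °C, 24 h
Reagents that add atoms: none
Why: Wittig olefination with a stabilised formyl ylide gives the E trisubstituted enal, and the product dienal is less electrophilic than 1, so a second homologation is slow.

Step 2
Reactants: 3 (2E,4E)-2,4-dimethylhepta-2,4-dienal; 4 ethyltriphenylphosphonium iodide
Product: 8 (2Z,4E,6E)-2-iodo-4,6-dimethylnona-2,4,6-triene, via ethylidenetriphenylphosphorane 5 (not isolated), via (1-iodoethyl)triphenylphosphonium iodide 6 (not isolated), via (1-iodoethylidene)triphenylphosphorane 7 (not isolated)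
Conditions: 4, n-BuLi, THF, 0 °C to rt; I2, THF, −78 °C; NaN(SiMe3)2, −78 to −20 °C; 3, −78 to −20 °C, dark
Reagents that add atoms: iodine, [I][I]
Why: In this Stork–Zhao-type iodo-olefination the non-stabilised α-iodo ylide 7 reacts under kinetic control through the cis-oxaphosphetane, so iodine ends up cis to the dienyl chain (Z) and the two E alkenes are untouched.

Step 3
Reactants: 9 diethyl 2-methylmalonate; 10 iodoform
Product: 11 diethyl 2-(diiodomethyl)-2-methylmalonate
Conditions: NaH, Et2O, reflux; then CHI3, reflux, 24 h
Reagents that add atoms: none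
Why: C-alkylation of the malonate enolate by iodoform (formal substitution, probably through capture of diiodocarbene) places CHI2 on the only nucleophilic carbon, and no stereocentre arises because the two ester arms are identical.

Step 4
Reactants: 11 diethyl 2-(diiodomethyl)-2-methylmalonate
Product: 12 (E)-3-iodo-2-methylprop-2-enoic acid
Conditions: KOH, EtOH–H2O (3:1), reflux, 24 h; then aq. HCl
Reagents that add atoms: potassium hydroxide, [K+].[OH-]
Why: Saponification followed by a Grob-type decarboxylative elimination of iodide gives the alkene, and the E isomer forms because the elimination runs through the conformer that keeps iodine away from the remaining carboxylate.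

Step 5
Reactants: 13 pentan-3-one; 14 dimethyl carbonate
Product: 15 methyl 2-methyl-3-oxopentanoate (racemic, configurationally labile)
Conditions: NaH, (MeO)2CO, THF, reflux; then aq. HCl
Reagents that add atoms: none
Why: This crossed Claisen condensation of a symmetrical ketone enolate with a carbonate is driven by formation of the β-keto ester enolate, which also blocks a second acylation; the labile centre is erased in step 6.

Step 6
Reactants: 12 (E)-3-iodo-2-methylprop-2-enoic acid; 15 methyl 2-methyl-3-oxopentanoate
Product: 19 4-hydroxy-6-[(E)-1-iodoprop-1-en-2-yl]-3,5-dimethyl-2H-pyran-2-one, via (E)-3-iodo-2-methylacryloyl chloride 16 (not isolated), via dilithio dianion 17 (not isolated), via triketo ester 18 (not isolated)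
Conditions: 12, (COCl)2, cat. DMF, CH2Cl2, 0 °C to rt, evaporate; 15 (2.2 equiv), LiN(i-Pr)2 (4.4 equiv), THF, −78 to 0 °C, then 16, −78 °C; aq. HCl; crude 18, DBU (2 equiv), PhMe, 60 °C; aq. HCl
Reagents that add atoms: none
Why: In this Weiler dianion γ-acylation (Claisen type) the acid chloride carbonyl outruns its β-carbon at −78 °C, DBU then lactonises the C5 enolate onto the methyl ester to give the 4-hydroxy-2-pyrone, and the alkene geometry is not involved.

Step 7
Reactants: 19 4-hydroxy-6-[(E)-1-iodoprop-1-en-2-yl]-3,5-dimethyl-2H-pyran-2-one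
Product: 21 2-[(E)-1-iodoprop-1-en-2-yl]-6-methoxy-3,5-dimethyl-4H-pyran-4-one, via 4-hydroxy-2-methoxypyrylium triflate 20 (not isolated)
Conditions: MeOTf (2 equiv), CH2Cl2, rt, 16 h; then aq. NaHCO3
Reagents that add atoms: methyl triflate, COS(=O)(=O)C(F)(F)F
Why: In this O-methylation the hard electrophile attacks the most basic oxygen of the neutral hydroxypyrone (the lactone carbonyl), and pyrylium 20 loses its OH proton on basic work-up to give the α-methoxy-γ-pyrone rather than the 4-methoxy-α-pyrone.

Step 8
Reactants: 8 (2Z,4E,6E)-2-iodo-4,6-dimethylnona-2,4,6-triene; 21 2-[(E)-1-iodoprop-1-en-2-yl]-6-methoxy-3,5-dimethyl-4H-pyran-4-one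
Product: 24 2-methoxy-3,5-dimethyl-6-[(2E,4Z,6E,8E)-4,6,8-trimethylundeca-2,4,6,8-tetraen-2-yl]-4H-pyran-4-one, via (Z)-trienyllithium 22 (not isolated), via (Z)-trienylzinc bromide 23 (not isolated)
Conditions: 8 (1.2 equiv), t-BuLi (2.4 equiv), Et2O, −78 °C; ZnBr2 (1.3 equiv), THF, −78 to 0 °C; 21, Pd(PPh3)4 (5 mol %), THF, 0 °C, dark; cold filtration through neutral alumina
Reagents that add atoms: none
Why: In this Negishi coupling, iodine–lithium exchange, transmetalation to zinc, oxidative addition of zerovalent palladium to 21 and reductive elimination all go with retention, so the two iodides fix the 2E,4Z geometry; the organozinc tolerates the pyrone and 0 °C keeps 24 open.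

Step 9
Reactants: 24 2-methoxy-3,5-dimethyl-6-[(2E,4Z,6E,8E)-4,6,8-trimethylundeca-2,4,6,8-tetraen-2-yl]-4H-pyran-4-one
Product: 25 2-methoxy-3,5-dimethyl-6-{(1R,6S)-1,3,5-trimethyl-6-[(2E)-pent-2-en-2-yl]cyclohexa-2,4-dien-1-yl}-4H-pyran-4-one (pyrone and pentenyl cis)
Conditions: catalyst A (5 mol %, enantiomer giving (1R,6S)-25), PhMe, 4 Å sieves, −30 °C, dark; Et3N quench. A is the imidodiphosphorimidate (IDPi) HN[P(=NSO2CF3)(O,O′-binaphthyl)]2 built from enantiopure 3,3′-bis[3,5-bis(trifluoromethyl)phenyl]-BINOL.
Reagents that add atoms: none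
Why: Proposed new method: the confined chiral acid protonates or strongly hydrogen-bonds the most basic site, the pyrone C4 carbonyl, which turns the pyrone into a 4-hydroxypyrylium acceptor at the triene terminus; charge delocalisation then makes the pyrone-bearing carbon a 2-alkylidenepyran (enol-ether) nucleophile and the far triene CH an allyl-cation-like electrophile, which should lower the barrier of the thermally allowed disrotatory 6π closure well below the uncatalysed one; the E,Z,E triene geometry places pyrone and pentenyl "outside", so they end up cis, and the O–H···anion contact inside the chiral pocket lets only one of the two helical folds of the s-cis,s-cis triene close, which sets both new centres as (1R,6S); turnover follows because the non-conjugated product pyrone is less basic than the polyenyl pyrone, and that pyrone buffers the acid so the diene is not protonated; the closest known reaction types are Lewis-acid-accelerated 6π electrocyclisation of carbonyl-substituted hexatrienes, chiral-phosphoric-acid-catalysed aza-6π electrocyclisation of unsaturated hydrazones, counteranion-controlled asymmetric Nazarov cyclisation, and anion-binding catalysis on 4-siloxypyrylium ions.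

Step 10
Reactants: 25 2-methoxy-3,5-dimethyl-6-{(1R,6S)-1,3,5-trimethyl-6-[(2E)-pent-2-en-2-yl]cyclohexa-2,4-dien-1-yl}-4H-pyran-4-one
Product: 26 2-methoxy-3,5-dimethyl-6-{(1R,4R,5R,6S)-2,4,6-trimethyl-5-[(2E)-pent-2-en-2-yl]-7-oxabicyclo[4.1.0]hept-2-en-4-yl}-4H-pyran-4-one (oxirane anti to the cis pyrone and pentenyl groups)
Conditions: dimethyldioxirane (1.0 equiv, acetone solution), CH2Cl2, −40 to −20 °C, dark
Reagents that add atoms: dimethyldioxirane, CC1(C)OO1
Why: In this Prilezhaev-type dioxirane epoxidation the s-cis ring diene is the most electron-rich π system, its C2=C3 half is screened by the quaternary C1, and the face carrying pyrone and pentenyl is blocked, so oxygen goes to C4=C5 from the opposite face and sets the oxirane centres (1R,6S); one equivalent under neutral cold conditions spares the side-chain alkene, the pyrone and the acid-labile vinyl oxirane.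

## Compound list
1 | (E)-2-methylpent-2-enal | CC/C=C(\C)C=O | starting material
2 | 2-(triphenylphosphoranylidene)propanal | CC(C=O)=P(c1ccccc1)(c1ccccc1)c1ccccc1 | starting material
3 | (2E,4E)-2,4-dimethylhepta-2,4-dienal | CC/C=C(\C)/C=C(\C)C=O | intermediate
4 | ethyltriphenylphosphonium iodide | CC[P+](c1ccccc1)(c1ccccc1)c1ccccc1.[I-] | starting material
5 | ethylidenetriphenylphosphorane | CC=P(c1ccccc1)(c1ccccc1)c1ccccc1 | intermediate
6 | (1-iodoethyl)triphenylphosphonium iodide (racemic, centre lost in the next event) | IC(C)[P+](c1ccccc1)(c1ccccc1)c1ccccc1.[I-] | intermediate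
7 | (1-iodoethylidene)triphenylphosphorane | IC(C)=P(c1ccccc1)(c1ccccc1)c1ccccc1 | intermediate
8 | (2Z,4E,6E)-2-iodo-4,6-dimethylnona-2,4,6-triene | CC/C=C(\C)/C=C(\C)/C=C(/C)I | intermediate
9 | diethyl 2-methylmalonate | CCOC(=O)C(C)C(=O)OCC | starting material
10 | iodoform | [I]C([I])[I] | starting material
11 | diethyl 2-(diiodomethyl)-2-methylmalonate | CCOC(=O)C(C)(C(=O)OCC)C([I])[I] | intermediate
12 | (E)-3-iodo-2-methylprop-2-enoic acid | OC(=O)/C(C)=C/I | intermediate
13 | pentan-3-one | CCC(=O)CC | starting material
14 | dimethyl carbonate | COC(=O)OC | starting material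
15 | methyl 2-methyl-3-oxopentanoate (racemic, labile centre erased in step 6) | CCC(=O)C(C)C(=O)OC | intermediate
16 | (E)-3-iodo-2-methylacryloyl chloride | O=C(Cl)/C(C)=C/I | intermediate
17 | dilithio dianion (bis-enolate) of 15 | [Li+].[Li+].CC=C([O-])C(C)=C([O-])OC | intermediate
18 | methyl (E)-7-iodo-2,4,6-trimethyl-3,5-dioxohept-6-enoate (mixture of diastereomers and enols) | COC(=O)C(C)C(=O)C(C)C(=O)/C(C)=C/I | intermediate
19 | 4-hydroxy-6-[(E)-1-iodoprop-1-en-2-yl]-3,5-dimethyl-2H-pyran-2-one | CC1=C(O)C(C)=C(/C(C)=C/I)OC1=O | intermediate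
20 | 4-hydroxy-6-[(E)-1-iodoprop-1-en-2-yl]-2-methoxy-3,5-dimethylpyrylium triflate | COc1[o+]c(/C(C)=C/I)c(C)c(O)c1C.[O-]S(=O)(=O)C(F)(F)F | intermediate
21 | 2-[(E)-1-iodoprop-1-en-2-yl]-6-methoxy-3,5-dimethyl-4H-pyran-4-one | COc1oc(/C(C)=C/I)c(C)c(=O)c1C | intermediate
22 | (2E,4E,6E)-4,6-dimethylnona-2,4,6-trien-2-yllithium | CC/C=C(\C)/C=C(\C)/C=C(/C)[Li] | intermediate
23 | (2Z,4E,6E)-4,6-dimethylnona-2,4,6-trien-2-ylzinc bromide | CC/C=C(\C)/C=C(\C)/C=C(/C)[Zn]Br | intermediate
24 | 2-methoxy-3,5-dimethyl-6-[(2E,4Z,6E,8E)-4,6,8-trimethylundeca-2,4,6,8-tetraen-2-yl]-4H-pyran-4-one | CC/C=C(\C)/C=C(\C)/C=C(/C)\C=C(/C)c1oc(OC)c(C)c(=O)c1C | intermediate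
25 | 2-methoxy-3,5-dimethyl-6-{(1R,6S)-1,3,5-trimethyl-6-[(2E)-pent-2-en-2-yl]cyclohexa-2,4-dien-1-yl}-4H-pyran-4-one | CC/C=C(\C)[C@H]1C(C)=CC(C)=C[C@@]1(C)c1oc(OC)c(C)c(=O)c1C | intermediate
26 | 2-methoxy-3,5-dimethyl-6-{(1R,4R,5R,6S)-2,4,6-trimethyl-5-[(2E)-pent-2-en-2-yl]-7-oxabicyclo[4.1.0]hept-2-en-4-yl}-4H-pyran-4-one | CC/C=C(\C)[C@H]1[C@]2(C)O[C@@H]2C(C)=C[C@@]1(C)c1oc(OC)c(C)c(=O)c1C | target

## Count and risks
Total steps: 10. Longest linear sequence: 7 (steps 3, 4, 6, 7, 8, 9, 10).

**Step 9 (the new reaction).**
- The acid may give too little rate gain over the racemic background closure.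
- It may divert the delocalised cation into a Nazarov-type 4π closure with cyclopropane formation, giving a bicyclo[3.1.0]hexene.
- It may scramble alkene geometry, which would give the trans diastereomer, or a [1,7]-hydrogen shift from the inward methyl may compete.
- The fallback uses known chemistry, sets out from 24 and comes back at 26, replacing steps 9 and 10. Compound 24 is heated in degassed toluene (90 °C, dark, BHT), so the uncatalysed disrotatory 6π closure gives the racemic cyclohexadiene F1. F1 is then put through a Shi epoxidation run as a kinetic resolution: fructose-derived ketone of the matched series (30 mol %), KHSO5, K2CO3 buffer, MeCN–dimethoxymethane–H2O, 0 °C, stopped near 45 % conversion. This converts the (1R,6S) enantiomer into 26 and leaves the mirror-image diene F2, which is removed by chromatography. The price is a ceiling of 50 % yield.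

**Step 10.**
- The side-chain trisubstituted alkene or the other half of the diene may compete with the intended alkene.
- The vinyl oxirane may open or over-oxidise.
- The fallback sets out from 25 and comes back at 26. Singlet oxygen (O2, tetraphenylporphyrin, CH2Cl2, −60 °C, light above 500 nm) adds only to the s-cis ring diene, in a [4+2] manner and on the free face. This gives the endoperoxide F3, with the O–O bridge across C2 and C5 of 25.
- PPh3 (1 equiv, PhMe, 0 °C to rt) then attacks the less hindered oxygen, the one on the CH carbon C2. The alkoxide left on the methyl-bearing C5 closes onto C4 in a syn SN2′ manner with loss of the phosphine oxide. This gives the C4–C5 oxirane and the C2=C3 alkene of 26 on the correct face.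

**Step 6.**
- The dianion may attack the β-carbon of 16, or O-acylate.
- Under DBU the C3 enolate oxygen of 18 may displace iodide (oxa-Michael addition–elimination), giving an unwanted γ-pyrone instead of lactonising.
- The fallback sets out from 15 and 16 and comes back at 19. It masks that oxygen and closes the ring through a ketene. Compound 15 is saponified (aq. NaOH, 0 °C) to 2-methyl-3-oxopentanoic acid F4, which is condensed with acetone (Ac2O, cat. H2SO4, 0 °C) to 6-ethyl-2,2,5-trimethyl-4H-1,3-dioxin-4-one F5.
- The lithium dienolate of F5 (LiN(i-Pr)2, THF, −78 °C) is acylated at its γ-carbon by 16 to give the acylated dioxinone F6. Heating F6 in toluene at 110 °C expels acetone, and the acylketene F7 is trapped at once by the neighbouring enol to give 19 under neutral conditions.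

## Further compounds
F1 | step 9 | racemic cis-cyclohexadiene (25 plus its mirror image) | CC/C=C(\C)[C@H]1C(C)=CC(C)=C[C@@]1(C)c1oc(OC)c(C)c(=O)c1C.CC/C=C(\C)[C@@H]1C(C)=CC(C)=C[C@]1(C)c1oc(OC)c(C)c(=O)c1C
F2 | step 9 | (1S,6R) mirror image of 25, left unreacted by the resolution | CC/C=C(\C)[C@@H]1C(C)=CC(C)=C[C@]1(C)c1oc(OC)c(C)c(=O)c1C
F3 | step 10 | endoperoxide of 25 (2,3-dioxabicyclo[2.2.2]oct-5-ene, O–O bridge anti to pyrone and pentenyl) | CC/C=C(\C)[C@H]1[C@@]2(C)C=C(C)[C@H](OO2)[C@@]1(C)c1oc(OC)c(C)c(=O)c1C
F4 | step 6 | 2-methyl-3-oxopentanoic acid (racemic, labile) | CCC(=O)C(C)C(O)=O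
F5 | step 6 | 6-ethyl-2,2,5-trimethyl-4H-1,3-dioxin-4-one | CCC1=C(C)C(=O)OC(C)(C)O1
F6 | step 6 | 6-[(E)-5-iodo-4-methyl-3-oxopent-4-en-2-yl]-2,2,5-trimethyl-4H-1,3-dioxin-4-one (racemic, centre erased on ring closure) | CC(C(=O)/C(C)=C/I)C1=C(C)C(=O)OC(C)(C)O1
F7 | step 6 | (E)-7-iodo-2,4,6-trimethyl-1-oxohepta-1,6-diene-3,5-dione (acylketene, transient) | CC(=C=O)C(=O)C(C)C(=O)/C(C)=C/I
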